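**Strategy**

1. With the 3'-OH masked as an acetate, ring C is cut at three bonds at once (C4a–C4, C4–C3 and O1–C2), which leaves a ring A aryl iodide, carbon monoxide (C4 and its oxygen) and a ring B aryl acetylene (C3 and C2).
2. The cut is possible because C4a lies on the symmetry line of ring A that passes through C4a and C7, with an oxygen-bearing carbon on either side (C8a–O1 and C5–OH). The ring A partner is therefore the symmetric 2-iodo-5-methoxyresorcinol, used as its diacetate, and either oxygen closes ring C to the same flavone.
3. Ring A, forward: 5-methoxyresorcinol, bis-MOM ether, lithiation and iodination between the two OMOM groups, diol, diacetate.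
4. Ring B, forward: 1,2,4-trimethoxybenzene, 3'-oxygen by lithiation, borylation and oxidation between two methoxy groups, acetate, iodide at C1' by electrophilic iodination, terminal alkyne by Sonogashira coupling and desilylation.
5. Rings A and B are bought as benzenes. Ring C is the only ring made, in the palladium-catalysed carbonylative annulation, and acetate methanolysis ends the route.
6. Stereochemistry: none to set, since the target has no stereocentre and no configurationally stable axis.

Key step: step 10

Remark: flavone numbering is used throughout (ring C: O1, C2, C3, C4; ring A: C4a, C5 to C8, C8a; ring B primed).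

**Route**

Step 1
Reactants: 1 5-methoxyresorcinol
Product: 2 1-methoxy-3,5-bis(methoxymethoxy)benzene
Conditions: MOMCl (2.5 equiv), i-Pr2NEt (3 equiv), CH2Cl2, 0 °C to rt
Reagents that add atoms: chloromethyl methyl ether, COCCl
Why: Williamson-type O-alkylation of both phenols by the α-chloro ether under a hindered amine base installs the two OMOM groups, which are the strong chelating directors needed for the lithiation in step 2.

Step 2
Reactants: 2 1-methoxy-3,5-bis(methoxymethoxy)benzene
Product: 4 2-iodo-5-methoxy-1,3-bis(methoxymethoxy)benzene, via 2-lithio-5-methoxy-1,3-bis(methoxymethoxy)benzene 3 (not isolated)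
Conditions: n-BuLi (1.1 equiv), THF, 0 °C; then I2 (1.2 equiv) in THF, −78 °C to rt; aq. Na2S2O3 work-up
Reagents that add atoms: iodine, II
Why: directed ortho-metalation, in which C2–H is the only proton flanked by two chelating OMOM groups and should be removed in preference to the positions between one OMOM and the weaker OMe director, followed by iodinolysis of the aryllithium.

Step 3
Reactants: 4 2-iodo-5-methoxy-1,3-bis(methoxymethoxy)benzene
Product: 5 2-iodo-5-methoxyresorcinol
Conditions: HCl (1.25 M in MeOH, 4 equiv), MeOH, 0 °C to rt, in the dark, stopped at full conversion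
Reagents that add atoms: none
Why: acid-catalysed acetal methanolysis (MOM removal) passes both methoxymethyl groups to methanol as dimethoxymethane; dilute acid, low temperature and short contact are chosen because the electron-rich iodine-bearing carbon is open to ipso-protonation.

Step 4
Reactants: 5 2-iodo-5-methoxyresorcinol
Product: 6 2-iodo-5-methoxy-1,3-phenylene diacetate
Conditions: Ac2O (3 equiv), pyridine, DMAP (cat.), CH2Cl2, 0 °C to rt, on the freshly prepared diol
Reagents that add atoms: acetic anhydride, CC(=O)OC(C)=O
Why: DMAP-catalysed O-acylation of both phenols gives the diacetate, in which the iodide is less electron-rich and the phenols stay masked until the amine of step 10 releases them.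

Step 5
Reactants: 7 1,2,4-trimethoxybenzene
Product: 10 2,3,6-trimethoxyphenol, via 3-lithio-1,2,4-trimethoxybenzene 8 (not isolated), via lithium trimethoxy(2,3,6-trimethoxyphenyl)borate 9 (not isolated)
Conditions: n-BuLi (1.1 equiv), THF, 0 °C to rt; B(OMe)3, −78 °C to rt; AcOH, 30% H2O2, 0 °C to rt
Reagents that add atoms: hydrogen peroxide, OO
Why: directed ortho-metalation at C3, the only C–H between two methoxy groups, followed by borylation and peroxide oxidation of the arylboron species (1,2-aryl shift from boron to oxygen) places the future 3'-oxygen between the 2'- and 4'-methoxy groups.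

Step 6
Reactants: 10 2,3,6-trimethoxyphenol
Product: 11 2,3,6-trimethoxyphenyl acetate
Conditions: Ac2O (1.5 equiv), pyridine, DMAP (cat.), CH2Cl2, rt
Reagents that add atoms: acetic anhydride, CC(=O)OC(C)=O
Why: DMAP-catalysed acetylation turns the OH into the weakly donating OAc, which removes the strongest para director so that the methoxy groups decide the site of the next electrophilic substitution, and the acetate then protects the 3'-oxygen to the end.

Step 7
Reactants: 11 2,3,6-trimethoxyphenyl acetate
Product: 12 3-iodo-2,5,6-trimethoxyphenyl acetate
Conditions: NIS (1.05 equiv), TFA (0.3 equiv), MeCN, 0 °C to rt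
Reagents that add atoms: N-iodosuccinimide, O=C1CCC(=O)N1I
Why: electrophilic aromatic iodination with acid-activated NIS, where C5 of 11 is ortho to the 6-OMe and para to the 2-OMe whereas C4 is ortho to the 3-OMe but para only to the acetoxy group, so iodine should enter at C5, the future C1'.

Step 8
Reactants: 12 3-iodo-2,5,6-trimethoxyphenyl acetate; 13 trimethylsilylacetylene
Product: 14 2,5,6-trimethoxy-3-[(trimethylsilyl)ethynyl]phenyl acetate
Conditions: PdCl2(PPh3)2 (3 mol %), CuI (5 mol %), Et3N, THF, 50 °C
Reagents that add atoms: none
Why: Sonogashira coupling of the aryl iodide with the silyl-capped alkyne, in which the tertiary amine base is not nucleophilic enough to cleave the aryl acetate and the silyl group rules out double arylation.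

Step 9
Reactants: 14 2,5,6-trimethoxy-3-[(trimethylsilyl)ethynyl]phenyl acetate
Product: 15 3-ethynyl-2,5,6-trimethoxyphenyl acetate
Conditions: TBAF (1.1 equiv), AcOH (1.2 equiv), THF, 0 °C
Reagents that add atoms: none
Why: fluoride-induced protodesilylation of the alkynylsilane, with acetic acid buffering the basicity of TBAF so that the aryl acetate should stay in place.

Step 10
Reactants: 6 2-iodo-5-methoxy-1,3-phenylene diacetate; 15 3-ethynyl-2,5,6-trimethoxyphenyl acetate; 16 carbon monoxide
Product: 19 3'-O-acetyl-5-hydroxy-7,2',4',5'-tetramethoxyflavone, via diacetoxyaryl ynone 17 (not isolated), via diethylamino enone 18 (not isolated)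
Conditions: PdCl2(PPh3)2 (5 mol %), dppp (5 mol %), thiourea (5 mol %), Et2NH (5 equiv), DBU (2 equiv), CO (1 atm), DMF, 40 °C
Reagents that add atoms: none
Why: Zerovalent palladium, generated in situ from PdCl2(PPh3)2, adds oxidatively to the C–I bond of 6, CO inserts to give the 2,6-diacetoxyaroyl palladium iodide, and base-assisted transfer of the acetylide of 15 followed by reductive elimination forms C4a–C4 and C4–C3, giving ynone 17. Diethylamine then aminolyses the two ring A acetates and adds to the ynone at C2 to give the β-(diethylamino)enone 18, and one of the two liberated phenol oxygens attacks C2 and expels diethylamine, which forms O1–C2 and closes the six-membered pyranone ring C (formally a 6-endo-dig closure of the ynone, in practice a 6-endo-trig addition–elimination on the enaminone). The closest known reaction type is the palladium-catalysed carbonylative annulation of o-iodophenyl acetates with terminal aryl acetylenes under CO in the presence of a secondary amine, which gives flavones; it is applied here to an iodide that carries an acetoxy group on both sides. The selectivity required is six-membered flavone closure over 5-exo attack at C3 (aurone), and the secondary amine secures it because in 18 the only electrophilic carbon within reach of the phenol is the amine-bearing C2; no choice between the two ring A oxygens is needed because 6 is mirror-symmetric about the line through C–I and C–OMe, and the oxygen that does not cyclise ends as the hydrogen-bonded 5-OH. No stereocentre is created, the acetates lower the electron density of the iodide for oxidative addition and keep the phenols masked until the ynone exists, and the 3'-acetate, flanked by two methoxy groups, should resist aminolysis at 40 °C and so keep the ring B phenol away from the aroyl palladium intermediate.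

Step 11
Reactants: 19 3'-O-acetyl-5-hydroxy-7,2',4',5'-tetramethoxyflavone
Product: 20 5,3'-dihydroxy-7,2',4',5'-tetramethoxyflavone
Conditions: K2CO3 (0.3 equiv), MeOH, rt; dilute HCl work-up
Reagents that add atoms: none
Why: base-catalysed transesterification of the hindered aryl acetate to methyl acetate frees the 3'-OH while the methyl ethers, the chelated 5-OH and the γ-pyrone are inert to carbonate in methanol at room temperature, and the same treatment would clear any ring A acetate that escaped aminolysis.

**Compound list**

1 | 5-methoxyresorcinol (5-methoxybenzene-1,3-diol) | COc1cc(O)cc(O)c1 | starting material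
2 | 1-methoxy-3,5-bis(methoxymethoxy)benzene | COCOc1cc(OC)cc(OCOC)c1 | intermediate
3 | 2-lithio-5-methoxy-1,3-bis(methoxymethoxy)benzene | [Li]c1c(OCOC)cc(OC)cc1OCOC | intermediate
4 | 2-iodo-5-methoxy-1,3-bis(methoxymethoxy)benzene | COCOc1cc(OC)cc(OCOC)c1I | intermediate
5 | 2-iodo-5-methoxyresorcinol (2-iodo-5-methoxybenzene-1,3-diol) | COc1cc(O)c(I)c(O)c1 | intermediate
6 | 2-iodo-5-methoxy-1,3-phenylene diacetate | COc1cc(OC(C)=O)c(I)c(OC(C)=O)c1 | intermediate
7 | 1,2,4-trimethoxybenzene | COc1ccc(OC)c(OC)c1 | starting material
8 | 3-lithio-1,2,4-trimethoxybenzene | COc1ccc(OC)c(OC)c1[Li] | intermediate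
9 | lithium trimethoxy(2,3,6-trimethoxyphenyl)borate | [Li+].CO[B-](OC)(OC)c1c(OC)ccc(OC)c1OC | intermediate
10 | 2,3,6-trimethoxyphenol | COc1ccc(OC)c(OC)c1O | intermediate
11 | 2,3,6-trimethoxyphenyl acetate | COc1ccc(OC)c(OC)c1OC(C)=O | intermediate
12 | 3-iodo-2,5,6-trimethoxyphenyl acetate | COc1cc(I)c(OC)c(OC(C)=O)c1OC | intermediate
13 | trimethylsilylacetylene | C#C[Si](C)(C)C | starting material
14 | 2,5,6-trimethoxy-3-[(trimethylsilyl)ethynyl]phenyl acetate | COc1cc(C#C[Si](C)(C)C)c(OC)c(OC(C)=O)c1OC | intermediate
15 | 3-ethynyl-2,5,6-trimethoxyphenyl acetate | C#Cc1cc(OC)c(OC)c(OC(C)=O)c1OC | intermediate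
16 | carbon monoxide | [C-]#[O+] | starting material
17 | 3-[3-(2,6-diacetoxy-4-methoxyphenyl)-3-oxoprop-1-yn-1-yl]-2,5,6-trimethoxyphenyl acetate | COc1cc(OC(C)=O)c(C(=O)C#Cc2cc(OC)c(OC)c(OC(C)=O)c2OC)c(OC(C)=O)c1 | intermediate
18 | 3-[(E)-1-(diethylamino)-3-(2,6-dihydroxy-4-methoxyphenyl)-3-oxoprop-1-en-1-yl]-2,5,6-trimethoxyphenyl acetate | COc1cc(O)c(C(=O)/C=C(/N(CC)CC)c2cc(OC)c(OC)c(OC(C)=O)c2OC)c(O)c1 | intermediate
19 | 3'-O-acetyl-5-hydroxy-7,2',4',5'-tetramethoxyflavone [3-(5-hydroxy-7-methoxy-4-oxo-4H-chromen-2-yl)-2,5,6-trimethoxyphenyl acetate] | COc1cc(O)c2c(=O)cc(-c3cc(OC)c(OC)c(OC(C)=O)c3OC)oc2c1 | intermediate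
20 | 5,3'-dihydroxy-7,2',4',5'-tetramethoxyflavone [5-hydroxy-2-(3-hydroxy-2,4,5-trimethoxyphenyl)-7-methoxy-4H-chromen-4-one] | COc1cc(O)c2c(=O)cc(-c3cc(OC)c(OC)c(O)c3OC)oc2c1 | target

**Count**

Total steps: 11. Longest linear sequence: 7 steps (steps 5, 6, 7, 8, 9, 10, 11, from 1,2,4-trimethoxybenzene). The ring A branch (steps 1 to 4) joins at step 10.

**Steps most likely to fail**

Step 10. The three events packed into one flask may fall out of step. Aminolysis of the ring A acetates may outrun oxidative addition, so that palladium meets a free, still more electron-rich and doubly flanked iodophenoxide that adds slowly and is reduced. Diethylamine may also capture the aroyl palladium intermediate as an amide before the alkyne does. The fallback separates the carbonylation from the ring closure and keeps nucleophilic amine and free phenols out of the palladium step. It sets out from the MOM-protected iodide 4 and the alkyne 15. A copper-free carbonylative Sonogashira coupling (PdCl2(PPh3)2, Et3N, CO 1 atm, THF, rt to 50 °C) would give the ynone 3-[3-(4-methoxy-2,6-bis(methoxymethoxy)phenyl)-3-oxoprop-1-yn-1-yl]-2,5,6-trimethoxyphenyl acetate F1. Conjugate addition of diethylamine (EtOH, rt) would give the enaminone 3-[(E)-1-(diethylamino)-3-(4-methoxy-2,6-bis(methoxymethoxy)phenyl)-3-oxoprop-1-en-1-yl]-2,5,6-trimethoxyphenyl acetate F2. HCl in MeOH at 50 °C would then remove both MOM groups, close ring C by addition–elimination with loss of diethylamine and methanolyse the 3'-acetate. The sequence thus comes back to the route at the target 20, and steps 3, 4 and 11 are not needed.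

Step 7. Iodination may be poorly regioselective. The 2-OMe of 11 is squeezed between OAc and OMe and twisted out of conjugation, so it loses part of its para-directing power, and attack at C4 could then compete with attack at C5. The fallback reverses the order, carbon first and oxygen second, and sets out from 7. NIS with catalytic TFA in MeCN should iodinate the only unhindered position that is ortho to one methoxy group and para to another, giving 1-iodo-2,4,5-trimethoxybenzene F3. Sonogashira coupling with 13 (PdCl2(PPh3)2, CuI, Et3N) would give trimethyl[(2,4,5-trimethoxyphenyl)ethynyl]silane F4. Directed ortho-metalation at the C–H between the 2- and 4-methoxy groups (s-BuLi, TMEDA, THF, −78 °C), B(OMe)3 and then H2O2/AcOH would give 2,5,6-trimethoxy-3-[(trimethylsilyl)ethynyl]phenol F5. Acetylation (Ac2O, pyridine, DMAP) brings the sequence back to the route at 14.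

Step 3. Ipso-protonation of the very electron-rich iodoarene during the acidic acetal cleavage may cause loss or migration of iodine. The fallback uses fluoride-labile instead of acid-labile acetals and sets out from 1. SEMCl and i-Pr2NEt in CH2Cl2 would give 1-methoxy-3,5-bis{[2-(trimethylsilyl)ethoxy]methoxy}benzene F6. Lithiation and iodination as in step 2 (n-BuLi, THF, 0 °C, then I2) would give 2-iodo-5-methoxy-1,3-bis{[2-(trimethylsilyl)ethoxy]methoxy}benzene F7. TBAF (THF, 50 °C) would then release both phenols without any acid, and the sequence comes back to the route at 5.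

**Further compounds**

F1 | step 10 | 3-[3-(4-methoxy-2,6-bis(methoxymethoxy)phenyl)-3-oxoprop-1-yn-1-yl]-2,5,6-trimethoxyphenyl acetate | COCOc1cc(OC)cc(OCOC)c1C(=O)C#Cc1cc(OC)c(OC)c(OC(C)=O)c1OC
F2 | step 10 | 3-[(E)-1-(diethylamino)-3-(4-methoxy-2,6-bis(methoxymethoxy)phenyl)-3-oxoprop-1-en-1-yl]-2,5,6-trimethoxyphenyl acetate | COCOc1cc(OC)cc(OCOC)c1C(=O)/C=C(/N(CC)CC)c1cc(OC)c(OC)c(OC(C)=O)c1OC
F3 | step 7 | 1-iodo-2,4,5-trimethoxybenzene | COc1cc(OC)c(OC)cc1I
F4 | step 7 | trimethyl[(2,4,5-trimethoxyphenyl)ethynyl]silane | COc1cc(OC)c(OC)cc1C#C[Si](C)(C)C
F5 | step 7 | 2,5,6-trimethoxy-3-[(trimethylsilyl)ethynyl]phenol | COc1cc(C#C[Si](C)(C)C)c(OC)c(O)c1OC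
F6 | step 3 | 1-methoxy-3,5-bis{[2-(trimethylsilyl)ethoxy]methoxy}benzene | COc1cc(OCOCC[Si](C)(C)C)cc(OCOCC[Si](C)(C)C)c1
F7 | step 3 | 2-iodo-5-methoxy-1,3-bis{[2-(trimethylsilyl)ethoxy]methoxy}benzene | COc1cc(OCOCC[Si](C)(C)C)c(I)c(OCOCC[Si](C)(C)C)c1
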